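Two questions stand over this flask: how much electrophile has reacted, and how much nucleophile is still free.

electrophile 5.0 mM (fed, over 0.25 s); solid nucleophile 2.00 equiv; gas 0.28 mM (held); time 15 s

- part of the electrophile that has reacted at 15 s
- share of free nucleophile in free nucleophile and protonated nucleophile together, at 15 s

- as a solid, counted per litre of solution: solid nucleophile
- at the start none of free base is dissolved
- at the start none of the solid nucleophile is in solution
- run time (flask): 15 s

    electrophile + nucleophile ⇌ acid set free + product (K1 = 3.64, k1 = 65.2 M⁻¹ s⁻¹)
    nucleophile + acid set free ⇌ protonated nucleophile, settled at all times (K2 = 1.69 × 10⁶ M⁻¹)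
    acid set free + free base ⇌ salt of the base (K3 = 1.2 × 10⁷ M⁻¹, k3 = 3350 M⁻¹ s⁻¹)
    solid nucleophile ⇌ nucleophile, rate k4*(cs4 - [nucleophile]) while solid is left; crystals form when [nucleophile] > cs4 (cs4 = 4.9 mM, k4 = 3.51 s⁻¹)
    gas ⇌ free base, rate k5*(csat - [free base]) (k5 = 22.3 s⁻¹, csat = 0.28 mM)

The rate of the first step is k·E·N, with E the electrophile, N the dissolved free nucleophile and k = 65.2 M⁻¹ s⁻¹, so N sets the order of the rate. A first estimate holds N at its solubility 4.9 mM. The step is then pseudo-first-order and leaves 0.829% of the electrophile at 15 s.

The objection is the solid's supply. If the acid set free takes a second nucleophile, each turnover costs two, and the charge converts 5.00 mM of electrophile. This capacity, the nucleophile charge divided by the two it costs per turnover, matches the electrophile charge. Once the solid is gone, N therefore equals 2E, and the rate turns second order in E.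

A doubt remains: free base might spare that second nucleophile. The rate of the path to the salt needs E late in the run, so the two-stage reckoning must come first.

N held at solubility brings E down to half that solubility in 2.23 s. Second-order decay then leaves 0.482 mM. Now the doubt can be computed: the salt path runs at 0.00260 mM s⁻¹, less than the first step's 0.0303 mM s⁻¹, so the cost of two stands. This gives 90.4% reacted and, from 2E divided by the electrophile charge plus E, a free share of 17.6%.

The forecast gives 90% and 18%, on the ground that “each electrophile converted uses up two nucleophiles”.

The simulation gives 90.0% and 18.5%, and the forecast holds within its margin. In this flask the forward half-life of electrophile by the first step, 2.7 s at 0.675 s, is far shorter than the 43 min of free base on its path to the salt, and at 15.0 s nucleophile stands at 1.02 mM beside 0.500 mM electrophile. The neighbour flask with 0.800 equiv of solid nucleophile has a capacity of 2.00 mM, or 40.0% of its charge, and it reaches 40.9% with solid nucleophile at 0%.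

The rate constants were drawn at random within sensible limits; the flask was simulated.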